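**Retrosynthetic overview**

1. Licoricidin 29 comes from its tris(triisopropylsilyl) ether 28 by fluoride cleavage. Ring C of 28 is closed at C4–C4a: C4 is a bare CH2 between the C3 stereocentre and C4a of the fully substituted ring A, so the bond is drawn from a carboxyl group one carbon beyond C4 (lost as CO2) and an iodide at C4a, both held in N-hydroxyphthalimide ester 27.
2. 27 comes from acid 26 and ester 24. 24 is made by rhodium/(S)-BINAP 1,4-addition of ring B boronic acid 23 to ring A aryloxy enoate 14, which sets C3 and already carries the O1–C2 bond.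
3. 14 comes from phloroglucinol 1: two MOM-directed lithiations place prenyl at C6 and iodine at C4a, O1 is alkylated with methyl 4-bromocrotonate 9, and the iodine then distinguishes O5 (methylated) from O7 (silylated).
4. 23 comes from resorcinol 15 via 2-iodoresorcinol: silylation, bromination, iodine-selective lithiation/prenylation, then bromine–lithium exchange/borylation.
5. Rings A and B are carried as preformed arenes; ring C is the only ring made, in step 17.

Key step: step 17

Remark: MOM = methoxymethyl, TIPS = triisopropylsilyl, prenyl = 3-methylbut-2-en-1-yl. The target is (3R). It is assumed that (S)-BINAP delivers the aryl group to the α-si face of the (E)-enoate 14, as it does for simple (E)-crotonates; if the sense were opposite, (R)-BINAP would be used.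

**Route**

Step 1
Reactants: 1 phloroglucinol (benzene-1,3,5-triol)
Product: 2 3,5-bis(methoxymethoxy)phenol
Conditions: MOMCl (2.0 equiv), i-Pr2NEt (2.2 equiv), DMF, 0 °C → rt; chromatographic separation from mono- and tris-ethers
Reagents that add atoms: chloromethyl methyl ether, COCCl
Why: Statistical Williamson-type O-alkylation of three equivalent phenols should give the bis-acetal beside separable mono- and tris-ethers, and since all hydroxyls are equivalent no regiochemical question arises.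

Step 2
Reactants: 2 3,5-bis(methoxymethoxy)phenol
Product: 3 [3,5-bis(methoxymethoxy)phenoxy]tri(propan-2-yl)silane
Conditions: TIPSCl, imidazole, DMF, rt
Reagents that add atoms: chlorotriisopropylsilane, CC(C)[Si](Cl)(C(C)C)C(C)C
Why: Imidazole-promoted silylation of the single free phenol puts a bulky, non-coordinating group on the oxygen that becomes O1.

Step 3
Reactants: 3 [3,5-bis(methoxymethoxy)phenoxy]tri(propan-2-yl)silane; 4 1-bromo-3-methylbut-2-ene (prenyl bromide)
Product: 6 [3,5-bis(methoxymethoxy)-4-(3-methylbut-2-en-1-yl)phenoxy]tri(propan-2-yl)silane, via aryllithium 5 (not isolated)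
Conditions: n-BuLi, THF, 0 °C; CuBr·SMe2 (10 mol%), 4, −78 °C → rt
Reagents that add atoms: none
Why: Directed ortho-metalation should occur at the carbon flanked by the two chelating MOM ethers (the future C6) and not beside the bulky silyl ether, and the aryllithium is allylated at the primary carbon of prenyl bromide (SN2).

Step 4
Reactants: 6 [3,5-bis(methoxymethoxy)-4-(3-methylbut-2-en-1-yl)phenoxy]tri(propan-2-yl)silane
Product: 8 [2-iodo-3,5-bis(methoxymethoxy)-4-(3-methylbut-2-en-1-yl)phenoxy]tri(propan-2-yl)silane, via aryllithium 7 (not isolated)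
Conditions: s-BuLi, TMEDA, THF, −78 °C; I2 in THF, −78 °C
Reagents that add atoms: iodine, II
Why: A second directed ortho-metalation can take place only at one of the two equivalent ring positions left, each ortho to a MOM ether, so the iodine quench places iodine beside the silyloxy group (the future C4a), and the low temperature suppresses O-to-C silyl migration.

Step 5
Reactants: 8 [2-iodo-3,5-bis(methoxymethoxy)-4-(3-methylbut-2-en-1-yl)phenoxy]tri(propan-2-yl)silane; 9 methyl (E)-4-bromobut-2-enoate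
Product: 11 methyl (E)-4-[2-iodo-3,5-bis(methoxymethoxy)-4-(3-methylbut-2-en-1-yl)phenoxy]but-2-enoate, via phenoxide 10 (not isolated)
Conditions: TBAF (1.05 equiv), THF, 0 °C; then 9 (1.3 equiv), 0 °C → rt
Reagents that add atoms: none
Why: Fluoride cleaves the only silyl ether and the naked phenoxide undergoes Williamson O-alkylation (SN2 at the allylic bromide), which fixes the oxygen beside iodine as O1 while both MOM acetals persist.

Step 6
Reactants: 11 methyl (E)-4-[2-iodo-3,5-bis(methoxymethoxy)-4-(3-methylbut-2-en-1-yl)phenoxy]but-2-enoate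
Product: 12 methyl (E)-4-[3,5-dihydroxy-2-iodo-4-(3-methylbut-2-en-1-yl)phenoxy]but-2-enoate
Conditions: HCl (1.25 M in MeOH), MeOH/THF, 0 °C → rt, stopped at full conversion
Reagents that add atoms: none
Why: Acid-catalysed transacetalisation in methanol removes both MOM groups as dimethoxymethane, and at or below room temperature this cleavage should be faster than acid-catalysed addition of the new phenols to the prenyl alkene.

Step 7
Reactants: 12 methyl (E)-4-[3,5-dihydroxy-2-iodo-4-(3-methylbut-2-en-1-yl)phenoxy]but-2-enoate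
Product: 13 methyl (E)-4-[3-hydroxy-2-iodo-4-(3-methylbut-2-en-1-yl)-5-(triisopropylsilyloxy)phenoxy]but-2-enoate
Conditions: TIPSCl (1.1 equiv), imidazole, DMF, 0 °C → rt
Reagents that add atoms: chlorotriisopropylsilane, CC(C)[Si](Cl)(C(C)C)C(C)C
Why: Sterically controlled phenol silylation: the hydroxyl between prenyl and hydrogen (future O7) should react with the bulky chlorosilane, whereas the hydroxyl wedged between iodine and prenyl (future O5) is doubly ortho-substituted and stays free.

Step 8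
Reactants: 13 methyl (E)-4-[3-hydroxy-2-iodo-4-(3-methylbut-2-en-1-yl)-5-(triisopropylsilyloxy)phenoxy]but-2-enoate
Product: 14 methyl (E)-4-[2-iodo-3-methoxy-4-(3-methylbut-2-en-1-yl)-5-(triisopropylsilyloxy)phenoxy]but-2-enoate
Conditions: MeI, K2CO3, acetone, 40 °C
Reagents that add atoms: iodomethane, CI
Why: Williamson methylation of the remaining acidic, ortho-iodinated phenol under mild carbonate conditions that leave the enoate and the aryl silyl ether intact.

Step 9
Reactants: 15 resorcinol (benzene-1,3-diol)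
Product: 16 2-iodobenzene-1,3-diol
Conditions: I2, NaHCO3, H2O, 0 °C → rt
Reagents that add atoms: iodine, II
Why: Electrophilic aromatic iodination of resorcinol in aqueous bicarbonate is an established route to the 2-iodo isomer, the position between the two hydroxyls.

Step 10
Reactants: 16 2-iodobenzene-1,3-diol
Product: 17 2-iodo-1,3-bis(triisopropylsilyloxy)benzene
Conditions: TIPSOTf (2.4 equiv), 2,6-lutidine, CH2Cl2, 0 °C → rt
Reagents that add atoms: triisopropylsilyl trifluoromethanesulfonate, CC(C)[Si](OS(=O)(=O)C(F)(F)F)(C(C)C)C(C)C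
Why: Silylation of both hindered ortho-iodophenol hydroxyls with the silyl triflate and a hindered pyridine base.

Step 11
Reactants: 17 2-iodo-1,3-bis(triisopropylsilyloxy)benzene
Product: 18 4-bromo-2-iodo-1,3-bis(triisopropylsilyloxy)benzene
Conditions: NBS (1.05 equiv), MeCN, 0 °C → rt
Reagents that add atoms: N-bromosuccinimide, O=C1CCC(=O)N1Br
Why: Electrophilic aromatic bromination should go to C4, para to one silyloxy group and ortho to the other (C4 and C6 are equivalent, C5 is not activated), and the first bromine slows a second substitution.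

Step 12
Reactants: 18 4-bromo-2-iodo-1,3-bis(triisopropylsilyloxy)benzene; 4 1-bromo-3-methylbut-2-ene (prenyl bromide)
Product: 20 1-bromo-3-(3-methylbut-2-en-1-yl)-2,4-bis(triisopropylsilyloxy)benzene, via aryllithium 19 (not isolated)
Conditions: n-BuLi (1.0 equiv), THF, −78 °C; CuBr·SMe2 (10 mol%), 4, −78 → 0 °C
Reagents that add atoms: none
Why: Iodine–lithium exchange is much faster than bromine–lithium exchange and gives the aryllithium flanked by two oxygens, which is allylated by prenyl bromide (SN2), so the bromide remains as the handle for boron.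

Step 13
Reactants: 20 1-bromo-3-(3-methylbut-2-en-1-yl)-2,4-bis(triisopropylsilyloxy)benzene
Product: 23 [3-(3-methylbut-2-en-1-yl)-2,4-bis(triisopropylsilyloxy)phenyl]boronic acid, via aryllithium 21 (not isolated), via lithium arylborate 22 (not isolated)
Conditions: n-BuLi, THF, −78 °C; B(Oi-Pr)3, −78 → 0 °C; dilute aq. HCl (pH 5), 0 °C
Reagents that add atoms: triisopropyl borate, CC(C)OB(OC(C)C)OC(C)C; water, O
Why: Bromine–lithium exchange followed by borylation with a trialkyl borate and mild hydrolysis, run at −78 °C so that the triisopropylsilyl group does not migrate from oxygen to the lithiated carbon.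

Step 14
Reactants: 14 methyl (E)-4-[2-iodo-3-methoxy-4-(3-methylbut-2-en-1-yl)-5-(triisopropylsilyloxy)phenoxy]but-2-enoate; 23 [3-(3-methylbut-2-en-1-yl)-2,4-bis(triisopropylsilyloxy)phenyl]boronic acid
Product: 24 methyl (3R)-4-[2-iodo-3-methoxy-4-(3-methylbut-2-en-1-yl)-5-(triisopropylsilyloxy)phenoxy]-3-[3-(3-methylbut-2-en-1-yl)-2,4-bis(triisopropylsilyloxy)phenyl]butanoate
Conditions: [RhCl(C2H4)2]2 (2.5 mol%), (S)-BINAP (5.5 mol%), aq. KOH (0.2 equiv), 23 (2.5 equiv), dioxane/H2O 10:1, 50 °C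
Reagents that add atoms: none
Why: Hayashi–Miyaura rhodium-catalysed asymmetric 1,4-addition, in which the aryl group passes from boron to the (S)-BINAP-bound rhodium hydroxide, the aryl–rhodium species inserts the (E)-enoate on its α-si face (the sense established for (E)-crotonates with this ligand) and water protonates the rhodium enolate, so that C3 is set as R; the doubly ortho-substituted C–I bond is expected to be inert to monovalent rhodium at this temperature.

Step 15
Reactants: 24 methyl (3R)-4-[2-iodo-3-methoxy-4-(3-methylbut-2-en-1-yl)-5-(triisopropylsilyloxy)phenoxy]-3-[3-(3-methylbut-2-en-1-yl)-2,4-bis(triisopropylsilyloxy)phenyl]butanoate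
Product: 26 (3R)-4-[2-iodo-3-methoxy-4-(3-methylbut-2-en-1-yl)-5-(triisopropylsilyloxy)phenoxy]-3-[3-(3-methylbut-2-en-1-yl)-2,4-bis(triisopropylsilyloxy)phenyl]butanoic acid, via stannyl ester 25 (not isolated)
Conditions: Me3SnOH (5 equiv), 1,2-dichloroethane, 70 °C; then 0.1 M aq. HCl wash
Reagents that add atoms: trimethyltin hydroxide, C[Sn](C)(C)O
Why: Mild ester hydrolysis with trimethyltin hydroxide proceeds through the stannyl ester and should leave the three aryl silyl ethers, the aryl iodide and C3 (not α to the carbonyl) untouched.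

Step 16
Reactants: 26 (3R)-4-[2-iodo-3-methoxy-4-(3-methylbut-2-en-1-yl)-5-(triisopropylsilyloxy)phenoxy]-3-[3-(3-methylbut-2-en-1-yl)-2,4-bis(triisopropylsilyloxy)phenyl]butanoic acid
Product: 27 1,3-dioxoisoindolin-2-yl (3R)-4-[2-iodo-3-methoxy-4-(3-methylbut-2-en-1-yl)-5-(triisopropylsilyloxy)phenoxy]-3-[3-(3-methylbut-2-en-1-yl)-2,4-bis(triisopropylsilyloxy)phenyl]butanoate
Conditions: N-hydroxyphthalimide, DIC, DMAP (10 mol%), CH2Cl2, 0 °C → rt
Reagents that add atoms: N-hydroxyphthalimide, O=C1c2ccccc2C(=O)N1O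
Why: Carbodiimide-mediated (Steglich-type) esterification of the acid with N-hydroxyphthalimide should give the redox-active ester under neutral conditions.

Step 17
Reactants: 27 1,3-dioxoisoindolin-2-yl (3R)-4-[2-iodo-3-methoxy-4-(3-methylbut-2-en-1-yl)-5-(triisopropylsilyloxy)phenoxy]-3-[3-(3-methylbut-2-en-1-yl)-2,4-bis(triisopropylsilyloxy)phenyl]butanoate
Product: 28 (3R)-5-methoxy-6-(3-methylbut-2-en-1-yl)-7-(triisopropylsilyloxy)-3-[3-(3-methylbut-2-en-1-yl)-2,4-bis(triisopropylsilyloxy)phenyl]chromane (licoricidin tris(triisopropylsilyl) ether)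
Conditions: NiCl2·glyme (20 mol%), 4,4′-di-tert-butyl-2,2′-bipyridine (24 mol%), LiCl (0.1 M), DMA, 5 mM in 27, undivided cell, reticulated vitreous carbon cathode, magnesium anode, constant current (about 2.5 F/mol), rt, argon
Reagents that add atoms: none
Why: Zerovalent nickel bearing the bipyridine ligand, formed at the cathode, inserts into the C4a–I bond, and after further cathodic reduction the aryl-nickel species passes one electron to the tethered N-hydroxyphthalimide ester, which fragments to phthalimide anion, CO2 and the primary C4 radical. The radical is captured by the aryl-nickel centre of the same molecule, and the resulting trivalent aryl(alkyl)nickel forms the C4–C4a bond by reductive elimination. The closest known reaction type is the nickel-electrocatalytic decarboxylative arylation of N-hydroxyphthalimide esters with aryl halides, used here within one molecule. Ring C closes as a six-membered ring through a seven-membered aryl(alkyl)nickelacycle that contains O1, C2, C3 and C4. No stereocentre is formed, and C3, one carbon away from the radical centre, keeps the configuration set in step 14. The step needs cross-coupling to beat hydrogen abstraction, dimerisation and coupling between molecules, which the tether and high dilution favour, and it needs bond formation at C4a and not C8, which the position of the iodide fixes, while the neutral reductive medium spares the prenyl alkenes and silyl ethers.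

Step 18
Reactants: 28 (3R)-licoricidin tris(triisopropylsilyl) ether
Product: 29 licoricidin, (3R)-3-[2,4-dihydroxy-3-(3-methylbut-2-en-1-yl)phenyl]-5-methoxy-6-(3-methylbut-2-en-1-yl)chroman-7-ol
Conditions: TBAF (4 equiv), AcOH (4 equiv), THF, 0 °C → rt, argon
Reagents that add atoms: none
Why: Fluoride-induced cleavage of the three aryl triisopropylsilyl ethers, buffered with acetic acid, should release licoricidin without acid strong enough to cyclise the prenyl groups onto the neighbouring phenols.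

**Compound list**

1 | phloroglucinol | Oc1cc(O)cc(O)c1 | starting material
2 | 3,5-bis(methoxymethoxy)phenol | COCOc1cc(O)cc(OCOC)c1 | intermediate
3 | [3,5-bis(methoxymethoxy)phenoxy]tri(propan-2-yl)silane | COCOc1cc(OCOC)cc(O[Si](C(C)C)(C(C)C)C(C)C)c1 | intermediate
4 | 1-bromo-3-methylbut-2-ene (prenyl bromide) | CC(C)=CCBr | starting material
5 | 2,6-bis(methoxymethoxy)-4-(triisopropylsilyloxy)phenyllithium | [Li]c1c(OCOC)cc(O[Si](C(C)C)(C(C)C)C(C)C)cc1OCOC | intermediate
6 | [3,5-bis(methoxymethoxy)-4-(3-methylbut-2-en-1-yl)phenoxy]tri(propan-2-yl)silane | COCOc1cc(O[Si](C(C)C)(C(C)C)C(C)C)cc(OCOC)c1CC=C(C)C | intermediate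
7 | 2,4-bis(methoxymethoxy)-3-(3-methylbut-2-en-1-yl)-6-(triisopropylsilyloxy)phenyllithium | [Li]c1c(O[Si](C(C)C)(C(C)C)C(C)C)cc(OCOC)c(CC=C(C)C)c1OCOC | intermediate
8 | [2-iodo-3,5-bis(methoxymethoxy)-4-(3-methylbut-2-en-1-yl)phenoxy]tri(propan-2-yl)silane | COCOc1cc(O[Si](C(C)C)(C(C)C)C(C)C)c(I)c(OCOC)c1CC=C(C)C | intermediate
9 | methyl (E)-4-bromobut-2-enoate | COC(=O)/C=C/CBr | starting material
10 | tetrabutylammonium 2-iodo-3,5-bis(methoxymethoxy)-4-(3-methylbut-2-en-1-yl)phenoxide | CCCC[N+](CCCC)(CCCC)CCCC.COCOc1cc([O-])c(I)c(OCOC)c1CC=C(C)C | intermediate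
11 | methyl (E)-4-[2-iodo-3,5-bis(methoxymethoxy)-4-(3-methylbut-2-en-1-yl)phenoxy]but-2-enoate | COC(=O)/C=C/COc1cc(OCOC)c(CC=C(C)C)c(OCOC)c1I | intermediate
12 | methyl (E)-4-[3,5-dihydroxy-2-iodo-4-(3-methylbut-2-en-1-yl)phenoxy]but-2-enoate | COC(=O)/C=C/COc1cc(O)c(CC=C(C)C)c(O)c1I | intermediate
13 | methyl (E)-4-[3-hydroxy-2-iodo-4-(3-methylbut-2-en-1-yl)-5-(triisopropylsilyloxy)phenoxy]but-2-enoate | COC(=O)/C=C/COc1cc(O[Si](C(C)C)(C(C)C)C(C)C)c(CC=C(C)C)c(O)c1I | intermediate
14 | methyl (E)-4-[2-iodo-3-methoxy-4-(3-methylbut-2-en-1-yl)-5-(triisopropylsilyloxy)phenoxy]but-2-enoate | COC(=O)/C=C/COc1cc(O[Si](C(C)C)(C(C)C)C(C)C)c(CC=C(C)C)c(OC)c1I | intermediate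
15 | resorcinol | Oc1cccc(O)c1 | starting material
16 | 2-iodobenzene-1,3-diol | Oc1cccc(O)c1I | intermediate
17 | 2-iodo-1,3-bis(triisopropylsilyloxy)benzene | CC(C)[Si](Oc1cccc(O[Si](C(C)C)(C(C)C)C(C)C)c1I)(C(C)C)C(C)C | intermediate
18 | 4-bromo-2-iodo-1,3-bis(triisopropylsilyloxy)benzene | CC(C)[Si](Oc1ccc(Br)c(O[Si](C(C)C)(C(C)C)C(C)C)c1I)(C(C)C)C(C)C | intermediate
19 | 3-bromo-2,6-bis(triisopropylsilyloxy)phenyllithium | [Li]c1c(O[Si](C(C)C)(C(C)C)C(C)C)ccc(Br)c1O[Si](C(C)C)(C(C)C)C(C)C | intermediate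
20 | 1-bromo-3-(3-methylbut-2-en-1-yl)-2,4-bis(triisopropylsilyloxy)benzene | CC(C)=CCc1c(O[Si](C(C)C)(C(C)C)C(C)C)ccc(Br)c1O[Si](C(C)C)(C(C)C)C(C)C | intermediate
21 | 3-(3-methylbut-2-en-1-yl)-2,4-bis(triisopropylsilyloxy)phenyllithium | [Li]c1ccc(O[Si](C(C)C)(C(C)C)C(C)C)c(CC=C(C)C)c1O[Si](C(C)C)(C(C)C)C(C)C | intermediate
22 | lithium triisopropoxy[3-(3-methylbut-2-en-1-yl)-2,4-bis(triisopropylsilyloxy)phenyl]borate | [Li+].CC(C)O[B-](OC(C)C)(OC(C)C)c1ccc(O[Si](C(C)C)(C(C)C)C(C)C)c(CC=C(C)C)c1O[Si](C(C)C)(C(C)C)C(C)C | intermediate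
23 | [3-(3-methylbut-2-en-1-yl)-2,4-bis(triisopropylsilyloxy)phenyl]boronic acid | OB(O)c1ccc(O[Si](C(C)C)(C(C)C)C(C)C)c(CC=C(C)C)c1O[Si](C(C)C)(C(C)C)C(C)C | intermediate
24 | methyl (3R)-4-[2-iodo-3-methoxy-4-(3-methylbut-2-en-1-yl)-5-(triisopropylsilyloxy)phenoxy]-3-[3-(3-methylbut-2-en-1-yl)-2,4-bis(triisopropylsilyloxy)phenyl]butanoate | COc1c(CC=C(C)C)c(O[Si](C(C)C)(C(C)C)C(C)C)cc(OC[C@@H](c2ccc(O[Si](C(C)C)(C(C)C)C(C)C)c(CC=C(C)C)c2O[Si](C(C)C)(C(C)C)C(C)C)CC(=O)OC)c1I | intermediate
25 | trimethylstannyl (3R)-4-[2-iodo-3-methoxy-4-(3-methylbut-2-en-1-yl)-5-(triisopropylsilyloxy)phenoxy]-3-[3-(3-methylbut-2-en-1-yl)-2,4-bis(triisopropylsilyloxy)phenyl]butanoate | COc1c(CC=C(C)C)c(O[Si](C(C)C)(C(C)C)C(C)C)cc(OC[C@@H](c2ccc(O[Si](C(C)C)(C(C)C)C(C)C)c(CC=C(C)C)c2O[Si](C(C)C)(C(C)C)C(C)C)CC(=O)O[Sn](C)(C)C)c1I | intermediate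
26 | (3R)-4-[2-iodo-3-methoxy-4-(3-methylbut-2-en-1-yl)-5-(triisopropylsilyloxy)phenoxy]-3-[3-(3-methylbut-2-en-1-yl)-2,4-bis(triisopropylsilyloxy)phenyl]butanoic acid | COc1c(CC=C(C)C)c(O[Si](C(C)C)(C(C)C)C(C)C)cc(OC[C@@H](c2ccc(O[Si](C(C)C)(C(C)C)C(C)C)c(CC=C(C)C)c2O[Si](C(C)C)(C(C)C)C(C)C)CC(=O)O)c1I | intermediate
27 | 1,3-dioxoisoindolin-2-yl (3R)-4-[2-iodo-3-methoxy-4-(3-methylbut-2-en-1-yl)-5-(triisopropylsilyloxy)phenoxy]-3-[3-(3-methylbut-2-en-1-yl)-2,4-bis(triisopropylsilyloxy)phenyl]butanoate | COc1c(CC=C(C)C)c(O[Si](C(C)C)(C(C)C)C(C)C)cc(OC[C@@H](c2ccc(O[Si](C(C)C)(C(C)C)C(C)C)c(CC=C(C)C)c2O[Si](C(C)C)(C(C)C)C(C)C)CC(=O)ON2C(=O)c3ccccc3C2=O)c1I | intermediate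
28 | (3R)-licoricidin tris(triisopropylsilyl) ether | COc1c(CC=C(C)C)c(O[Si](C(C)C)(C(C)C)C(C)C)cc2c1C[C@H](c1ccc(O[Si](C(C)C)(C(C)C)C(C)C)c(CC=C(C)C)c1O[Si](C(C)C)(C(C)C)C(C)C)CO2 | intermediate
29 | licoricidin | COc1c(CC=C(C)C)c(O)cc2c1C[C@H](c1ccc(O)c(CC=C(C)C)c1O)CO2 | target

**Step count**

Total: 18 steps. Longest linear sequence: 13 steps (steps 1–8, then 14–18). The ring B branch is steps 9–13.

**Steps most likely to fail**

1. Step 17. The C4 radical may be reduced by hydrogen abstraction, dimerise or couple between molecules, or insertion into the hindered, electron-rich C4a–I bond may lag behind reduction of the ester, so that open-chain products form instead of ring C. Fallback, setting out from acid 26 and returning at 28: the same C4 radical is generated oxidatively from the carboxylate by nickel/photoredox decarboxylative arylation ([Ir(dF(CF3)ppy)2(dtbbpy)]PF6, NiCl2·glyme, 4,4′-di-tert-butyl-2,2′-bipyridine, Cs2CO3, DMF, blue LEDs, 5 mM), which needs neither the redox-active ester nor a cathode; this fallback makes no new compound (F0).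

2. Step 14. Transfer of the hindered, electron-rich aryl group from boron may be slow and lose out to protodeboronation, rhodium may attack the C4a–I bond, or facial control on the acyclic enoate may be weak. Fallback, setting out from 23 and 8 and returning at 24:
   - 23 is added to furan-2(5H)-one with Rh(acac)(C2H4)2/(R)-BINAP in dioxane/H2O at 100 °C, a cyclic acceptor that carries no aryl iodide, to give (4R)-4-[3-(3-methylbut-2-en-1-yl)-2,4-bis(triisopropylsilyloxy)phenyl]dihydrofuran-2(3H)-one F1.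
   - KOH in aqueous THF at 0 °C opens the lactone to potassium (3R)-4-hydroxy-3-[3-(3-methylbut-2-en-1-yl)-2,4-bis(triisopropylsilyloxy)phenyl]butanoate F2, and iodomethane in DMF converts it into methyl (3R)-4-hydroxy-3-[3-(3-methylbut-2-en-1-yl)-2,4-bis(triisopropylsilyloxy)phenyl]butanoate F3, used at once.
   - 8 is desilylated with TBAF/AcOH to 2-iodo-3,5-bis(methoxymethoxy)-4-(3-methylbut-2-en-1-yl)phenol F4.
   - Mitsunobu etherification of F3 with F4 (PPh3, DIAD, THF, 0 °C) gives methyl (3R)-4-[2-iodo-3,5-bis(methoxymethoxy)-4-(3-methylbut-2-en-1-yl)phenoxy]-3-[3-(3-methylbut-2-en-1-yl)-2,4-bis(triisopropylsilyloxy)phenyl]butanoate F5.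
   - HCl in MeOH frees the two ring A phenols to give methyl (3R)-4-[3,5-dihydroxy-2-iodo-4-(3-methylbut-2-en-1-yl)phenoxy]-3-[3-(3-methylbut-2-en-1-yl)-2,4-bis(triisopropylsilyloxy)phenyl]butanoate F6.
   - TIPSCl/imidazole silylates O7 to give methyl (3R)-4-[3-hydroxy-2-iodo-4-(3-methylbut-2-en-1-yl)-5-(triisopropylsilyloxy)phenoxy]-3-[3-(3-methylbut-2-en-1-yl)-2,4-bis(triisopropylsilyloxy)phenyl]butanoate F7.
   - Iodomethane/K2CO3 methylates O5 and returns the route at 24.

3. Step 4. The base may deprotonate the benzylic–allylic CH2 of the prenyl group, or the silyl group may migrate from oxygen to carbon in the aryllithium, instead of clean ring lithiation and iodination. Fallback, setting out from 3 and returning at 8: 3 is iodinated twice with N-iodosuccinimide (2.1 equiv, MeCN) before any alkene is present, first between the two MOM ethers and then at one of the two equivalent positions beside the silyl ether, to give [2,4-diiodo-3,5-bis(methoxymethoxy)phenoxy]tri(propan-2-yl)silane F8. n-BuLi (1.0 equiv, THF, −78 °C) then exchanges the iodine flanked by the two chelating MOM ethers to give 3-iodo-2,6-bis(methoxymethoxy)-4-(triisopropylsilyloxy)phenyllithium F9, and prenyl bromide 4 alkylates it to give 8.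

**Further compounds**

F0 | step 17 | none | none
F1 | step 14 | (4R)-4-[3-(3-methylbut-2-en-1-yl)-2,4-bis(triisopropylsilyloxy)phenyl]dihydrofuran-2(3H)-one | O=C1C[C@@H](CO1)c1ccc(O[Si](C(C)C)(C(C)C)C(C)C)c(CC=C(C)C)c1O[Si](C(C)C)(C(C)C)C(C)C
F2 | step 14 | potassium (3R)-4-hydroxy-3-[3-(3-methylbut-2-en-1-yl)-2,4-bis(triisopropylsilyloxy)phenyl]butanoate | [K+].[O-]C(=O)C[C@@H](CO)c1ccc(O[Si](C(C)C)(C(C)C)C(C)C)c(CC=C(C)C)c1O[Si](C(C)C)(C(C)C)C(C)C
F3 | step 14 | methyl (3R)-4-hydroxy-3-[3-(3-methylbut-2-en-1-yl)-2,4-bis(triisopropylsilyloxy)phenyl]butanoate | COC(=O)C[C@@H](CO)c1ccc(O[Si](C(C)C)(C(C)C)C(C)C)c(CC=C(C)C)c1O[Si](C(C)C)(C(C)C)C(C)C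
F4 | step 14 | 2-iodo-3,5-bis(methoxymethoxy)-4-(3-methylbut-2-en-1-yl)phenol | COCOc1cc(O)c(I)c(OCOC)c1CC=C(C)C
F5 | step 14 | methyl (3R)-4-[2-iodo-3,5-bis(methoxymethoxy)-4-(3-methylbut-2-en-1-yl)phenoxy]-3-[3-(3-methylbut-2-en-1-yl)-2,4-bis(triisopropylsilyloxy)phenyl]butanoate | COC(=O)C[C@@H](COc1cc(OCOC)c(CC=C(C)C)c(OCOC)c1I)c1ccc(O[Si](C(C)C)(C(C)C)C(C)C)c(CC=C(C)C)c1O[Si](C(C)C)(C(C)C)C(C)C
F6 | step 14 | methyl (3R)-4-[3,5-dihydroxy-2-iodo-4-(3-methylbut-2-en-1-yl)phenoxy]-3-[3-(3-methylbut-2-en-1-yl)-2,4-bis(triisopropylsilyloxy)phenyl]butanoate | COC(=O)C[C@@H](COc1cc(O)c(CC=C(C)C)c(O)c1I)c1ccc(O[Si](C(C)C)(C(C)C)C(C)C)c(CC=C(C)C)c1O[Si](C(C)C)(C(C)C)C(C)C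
F7 | step 14 | methyl (3R)-4-[3-hydroxy-2-iodo-4-(3-methylbut-2-en-1-yl)-5-(triisopropylsilyloxy)phenoxy]-3-[3-(3-methylbut-2-en-1-yl)-2,4-bis(triisopropylsilyloxy)phenyl]butanoate | COC(=O)C[C@@H](COc1cc(O[Si](C(C)C)(C(C)C)C(C)C)c(CC=C(C)C)c(O)c1I)c1ccc(O[Si](C(C)C)(C(C)C)C(C)C)c(CC=C(C)C)c1O[Si](C(C)C)(C(C)C)C(C)C
F8 | step 4 | [2,4-diiodo-3,5-bis(methoxymethoxy)phenoxy]tri(propan-2-yl)silane | COCOc1cc(O[Si](C(C)C)(C(C)C)C(C)C)c(I)c(OCOC)c1I
F9 | step 4 | 3-iodo-2,6-bis(methoxymethoxy)-4-(triisopropylsilyloxy)phenyllithium | COCOc1cc(O[Si](C(C)C)(C(C)C)C(C)C)c(I)c(OCOC)c1[Li]
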